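**Strategy.** Ring B is cut at C7–C8 and C9–C10. The tetrasubstituted C8=C9 alkene, with its C17 methyl and the C11 carbon, is read as the two alkyne carbons of methyl but-2-ynoate; the C6 oxygen and C5–C10 belong to a ring A 2-silyloxydiene. One intermolecular Diels–Alder reaction joins the two fragments, closes ring B, creates quaternary C10 and leaves C11 as an ester and C6 as a masked ketone. The diene is an enantiopure 1-(1-triethylsilyloxyvinyl)-2-methylcyclohexene carrying the C2 and C19 oxygens as tert-butyldimethylsilyl ethers, so that the enol silyl group can later be removed alone.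

Key step: step 14

Remark: labdane numbering is used (C1–C10 decalin; C11–C16 side chain with C15 the lactone carbonyl and C16 the OCH2; C17 on C8; C18 α-methyl and C19 β-CH2O on C4; C20 on C10); α is the face opposite to C20; TBS = tert-butyldimethylsilyl, TES = triethylsilyl.

## Route

Step 1
Reactants: 1 1,4-dioxaspiro[4.5]dec-6-en-8-one
Product: 2 (8R)-1,4-dioxaspiro[4.5]dec-6-en-8-ol
Conditions: (S)-Me-CBS oxazaborolidine [(S)-1-methyl-3,3-diphenyltetrahydro-1H,3H-pyrrolo[1,2-c][1,3,2]oxazaborole] (0.2 equiv), catecholborane, toluene, −78 °C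
Reagents that add atoms: none
Why: Corey–Bakshi–Shibata reduction: the alkene arm of the enone acts as the large group, so the (S)-oxazaborolidine should deliver hydride to the face that gives the (R)-carbinol, the future C2 with its α oxygen.

Step 2
Reactants: 2 (8R)-1,4-dioxaspiro[4.5]dec-6-en-8-ol
Product: 3 (8R)-8-(TBSO)-1,4-dioxaspiro[4.5]dec-6-ene
Conditions: TBSCl, imidazole, DMF, rt
Reagents that add atoms: tert-butyldimethylsilyl chloride CC(C)(C)[Si](C)(C)Cl
Why: Silyl ether formation on a secondary allylic alcohol, which blocks the C2 hydroxyl for the rest of the route.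

Step 3
Reactants: 3 (8R)-8-(TBSO)-1,4-dioxaspiro[4.5]dec-6-ene
Product: 4 (4R)-4-(TBSO)cyclohex-2-en-1-one
Conditions: pyridinium p-toluenesulfonate (cat.), acetone/H2O, 55 °C
Reagents that add atoms: water O
Why: Acid-catalysed acetal hydrolysis frees the enone while the secondary silyl ether and the carbinol centre stay untouched.

Step 4
Reactants: 4 (4R)-4-(TBSO)cyclohex-2-en-1-one
Product: 5 (4R)-4-(TBSO)-2-(hydroxymethyl)cyclohex-2-en-1-one
Conditions: 37% aq. HCHO, DMAP (0.3 equiv), THF/H2O, rt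
Reagents that add atoms: formaldehyde C=O
Why: Morita–Baylis–Hillman reaction with formaldehyde puts the C19 hydroxymethyl group on the α-carbon of the enone (future C4), a reaction known for γ-oxygenated cyclohexenones.

Step 5
Reactants: 5 (4R)-4-(TBSO)-2-(hydroxymethyl)cyclohex-2-en-1-one
Product: 6 (4R)-4-(TBSO)-2-[(TBSO)methyl]cyclohex-2-en-1-one
Conditions: TBSCl, imidazole, CH2Cl2, 0 °C → rt
Reagents that add atoms: tert-butyldimethylsilyl chloride CC(C)(C)[Si](C)(C)Cl
Why: Silyl ether formation on the primary allylic alcohol, so that only one free hydroxyl will later direct the cyclopropanation.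

Step 6
Reactants: 6 (4R)-4-(TBSO)-2-[(TBSO)methyl]cyclohex-2-en-1-one
Product: 7 (1S,4R)-4-(TBSO)-2-[(TBSO)methyl]cyclohex-2-en-1-ol (1,4-cis)
Conditions: (R)-Me-CBS oxazaborolidine [(R)-1-methyl-3,3-diphenyltetrahydro-1H,3H-pyrrolo[1,2-c][1,3,2]oxazaborole] (0.2 equiv), catecholborane, toluene, −78 °C
Reagents that add atoms: none
Why: Corey–Bakshi–Shibata reduction of a 2-substituted enone, a favourable substrate class: the (R)-catalyst should give the (1S)-carbinol cis to the silyloxy group, the face that hydride attack anti to that group is also expected to favour.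

Step 7
Reactants: 7 (1S,4R)-4-(TBSO)-2-[(TBSO)methyl]cyclohex-2-en-1-ol
Product: 8 (1R,2S,5R,6S)-5-(TBSO)-1-[(TBSO)methyl]bicyclo[4.1.0]heptan-2-ol
Conditions: Et2Zn, CH2I2, CH2Cl2, 0 °C → rt
Reagents that add atoms: diiodomethane ICI
Why: Hydroxyl-directed Simmons–Smith cyclopropanation (diethylzinc variant): the zinc alkoxide delivers the methylene to the alkene face cis to the free hydroxyl, which fixes C4 with the bridge CH2 (future C18) cis to the C2 oxygen and the CH2OTBS group trans.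

Step 8
Reactants: 8 (1R,2S,5R,6S)-5-(TBSO)-1-[(TBSO)methyl]bicyclo[4.1.0]heptan-2-ol
Product: 9 (1S,2R,4R)-4-(TBSO)-2-[(TBSO)methyl]-2-methylcyclohexan-1-ol
Conditions: H2 (4 atm), PtO2, NaOAc, EtOAc/AcOH, rt
Reagents that add atoms: none
Why: Catalytic hydrogenolysis of the cyclopropane at its least substituted bond (C3–CH2) should turn the bridge carbon into the C18 methyl on quaternary C4, with the configuration from step 7 retained.

Step 9
Reactants: 9 (1S,2R,4R)-4-(TBSO)-2-[(TBSO)methyl]-2-methylcyclohexan-1-ol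
Product: 10 (2R,4R)-4-(TBSO)-2-[(TBSO)methyl]-2-methylcyclohexan-1-one
Conditions: Dess–Martin periodinane, CH2Cl2, rt
Reagents that add atoms: none
Why: Dess–Martin oxidation of the hindered secondary alcohol gives the C5 ketone; the directing carbinol centre is no longer needed.

Step 10
Reactants: 10 (2R,4R)-4-(TBSO)-2-[(TBSO)methyl]-2-methylcyclohexan-1-one
Product: 11 (2R,4R,6S)-4-(TBSO)-2-[(TBSO)methyl]-2,6-dimethylcyclohexan-1-one
Conditions: LiN(iPr)2, THF, −78 °C; MeI, −78 → 0 °C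
Reagents that add atoms: iodomethane CI
Why: Enolate alkylation is regiospecific because only C10 can be deprotonated; the new centre (equatorial-methyl epimer drawn) is planarised again in step 11, so its configuration does not matter.

Step 11
Reactants: 11 (2R,4R,6S)-4-(TBSO)-2-[(TBSO)methyl]-2,6-dimethylcyclohexan-1-one
Product: 12 (4R,6R)-4-(TBSO)-6-[(TBSO)methyl]-2,6-dimethylcyclohex-1-en-1-yl trifluoromethanesulfonate
Conditions: KN(SiMe3)2, THF, −78 → 0 °C; PhNTf2
Reagents that add atoms: N-phenylbis(trifluoromethanesulfonimide) O=S(=O)(N(c1ccccc1)S(=O)(=O)C(F)(F)F)C(F)(F)F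
Why: Enol triflate formation from the potassium enolate, which can form only toward C10 and so gives the tetrasubstituted C5=C10 triflate.

Step 12
Reactants: 12 (4R,6R)-4-(TBSO)-6-[(TBSO)methyl]-2,6-dimethylcyclohex-1-en-1-yl trifluoromethanesulfonate
Product: 14 1-[(4R,6S)-4-(TBSO)-6-[(TBSO)methyl]-2,6-dimethylcyclohex-1-en-1-yl]ethan-1-one, via ethoxydiene 13 (not isolated)
Conditions: CH2=C(OEt)SnBu3, Pd(PPh3)4 (5 mol%), LiCl, THF, 65 °C; then 1 M HCl, 0 °C
Reagents that add atoms: tributyl(1-ethoxyvinyl)stannane CCCC[Sn](CCCC)(CCCC)C(=C)OCC; water O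
Why: Stille coupling of the vinyl triflate with an acetyl anion equivalent, followed by hydrolysis of the ethyl enol ether, installs C6 and C7 as the methyl ketone.

Step 13
Reactants: 14 1-[(4R,6S)-4-(TBSO)-6-[(TBSO)methyl]-2,6-dimethylcyclohex-1-en-1-yl]ethan-1-one
Product: 15 triethyl({1-[(4R,6S)-4-(TBSO)-6-[(TBSO)methyl]-2,6-dimethylcyclohex-1-en-1-yl]ethenyl}oxy)silane
Conditions: LiN(iPr)2, THF, −78 °C; Et3SiCl, −78 → 0 °C
Reagents that add atoms: chlorotriethylsilane CC[Si](Cl)(CC)CC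
Why: Kinetic deprotonation of the methyl ketone at C7 and O-silylation (silyl enol ether formation) give the cross-conjugated 2-silyloxydiene; the more labile triethylsilyl group is chosen so that it can be cleaved later beside the two TBS ethers.

Step 14
Reactants: 15 triethyl({1-[(4R,6S)-4-(TBSO)-6-[(TBSO)methyl]-2,6-dimethylcyclohex-1-en-1-yl]ethenyl}oxy)silane; 16 methyl but-2-ynoate
Product: 17 methyl 2α,19-bis(TBSO)-6-(TESO)-12,13,14,15,16-pentanorlabda-5,8-dien-11-oate
Conditions: 16 (5 equiv), BHT (cat.), toluene, 150 °C, sealed tube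
Reagents that add atoms: none
Why: A thermal, concerted but asynchronous [4+2] cycloaddition of normal electron demand joins the HOMO of the diene C7=C6(OTES)–C5=C10 with the LUMO of the ynoate and forms C7–C8 and C9–C10 in one step. The closest known reactions are Diels–Alder additions of 1-(1-silyloxyvinyl)cycloalkenes and of 1-vinyl-2,6,6-trimethylcyclohexene to acetylenic esters, which give 1,4-cyclohexadienes. Ring B is closed by the cycloaddition itself, as a six-membered ring formed suprafacially on both partners with no separate cyclisation event. The only new stereocentre, C10, should be set by approach of the linear alkyne to the diene face anti to the pseudoaxial C19 CH2OTBS group on C4, a conformation locked by the equatorial C2 OTBS group, so that C20 ends cis to C19. The step needs para regioselectivity, which is secured because the largest HOMO coefficient lies on the unsubstituted terminus C7 (oxygen donor on C6, alkyl groups on C10) and meets the ester β-carbon C8, placing the ester carbon on C9. The 1,4-diene cannot aromatise because C10 is quaternary, and the enol ether keeps C6 as a protected ketone.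

Step 15
Reactants: 17 methyl 2α,19-bis(TBSO)-6-(TESO)-12,13,14,15,16-pentanorlabda-5,8-dien-11-oate
Product: 18 2α,19-bis(TBSO)-6-(TESO)-12,13,14,15,16-pentanorlabda-5,8-dien-11-ol
Conditions: iBu2AlH (3 equiv), CH2Cl2, −78 → 0 °C
Reagents that add atoms: none
Why: Ester reduction with iBu2AlH gives the primary allylic alcohol, while the silyl enol ether and the silyl ethers are inert to the hydride, so C6 stays masked.

Step 16
Reactants: 18 2α,19-bis(TBSO)-6-(TESO)-12,13,14,15,16-pentanorlabda-5,8-dien-11-ol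
Product: 20 11-chloro-2α,19-bis(TBSO)-6-(TESO)-12,13,14,15,16-pentanorlabda-5,8-diene, via mesylate 19 (not isolated)
Conditions: MsCl, LiCl, 2,4,6-collidine, DMF, 0 °C
Reagents that add atoms: lithium chloride [Li+].[Cl-]
Why: Mesylation and in situ SN2 displacement by chloride under buffered conditions should give the primary allylic chloride without allylic shift, since the other allyl terminus C8 is fully substituted.

Step 17
Reactants: 21 furan-3-ylmethanol
Product: 22 3-(chloromethyl)furan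
Conditions: SOCl2, pyridine, Et2O, 0 °C
Reagents that add atoms: thionyl chloride O=S(Cl)Cl
Why: Chlorodehydroxylation of a primary furylmethyl alcohol with thionyl chloride and pyridine; the labile chloride is used at once.

Step 18
Reactants: 20 11-chloro-2α,19-bis(TBSO)-6-(TESO)-12,13,14,15,16-pentanorlabda-5,8-diene; 22 3-(chloromethyl)furan
Product: 24 2α,19-bis(TBSO)-6-(TESO)-15,16-epoxylabda-5,8,13(16),14-tetraene, via Grignard reagent 23 (not isolated)
Conditions: 22, Mg, THF, 0 °C; then 20, Li2CuCl4 (5 mol%), THF, −20 → 0 °C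
Reagents that add atoms: none
Why: Copper-catalysed cross-coupling of an allylic chloride with (furan-3-ylmethyl)magnesium chloride, a known route to furanoterpenes, should form C11–C12 at the primary carbon because the SN2' terminus C8 is fully substituted.

Step 19
Reactants: 24 2α,19-bis(TBSO)-6-(TESO)-15,16-epoxylabda-5,8,13(16),14-tetraene
Product: 25 2α,19-bis(TBSO)-15,16-epoxy-5α-labda-8,13(16),14-trien-6-one
Conditions: Bu4NF (1.2 equiv), AcOH (1.5 equiv), THF, −78 → −30 °C
Reagents that add atoms: none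
Why: Fluoride cleaves the triethylsilyl enol ether far faster than the alkyl TBS ethers (desilylation of a silyl enol ether), and kinetic protonation of the enolate at C5 by acetic acid from the α face, anti to C19 and C20, should give the trans ring fusion without moving the C8=C9 alkene into conjugation.

Step 20
Reactants: 25 2α,19-bis(TBSO)-15,16-epoxy-5α-labda-8,13(16),14-trien-6-one
Product: 26 2α,19-bis(TBSO)-15,16-epoxy-5α-labda-8,13(16),14-trien-6α-ol
Conditions: Li, NH3(l), THF, EtOH, −78 °C; NH4Cl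
Reagents that add atoms: none
Why: Dissolving-metal reduction of a cyclohexanone gives the thermodynamically preferred equatorial alcohol, here 6α, whereas hydride reagents would attack from the α face and give the axial 6β-alcohol; the isolated alkene, the furan and the silyl ethers should not be reduced.

Step 21
Reactants: 26 2α,19-bis(TBSO)-15,16-epoxy-5α-labda-8,13(16),14-trien-6α-ol
Product: 27 6α-acetoxy-2α,19-bis(TBSO)-15,16-epoxy-5α-labda-8,13(16),14-triene
Conditions: Ac2O, DMAP, pyridine, rt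
Reagents that add atoms: acetic anhydride CC(=O)OC(C)=O
Why: DMAP-catalysed acetylation (esterification) of the only free hydroxyl.

Step 22
Reactants: 27 6α-acetoxy-2α,19-bis(TBSO)-15,16-epoxy-5α-labda-8,13(16),14-triene
Product: 29 6α-acetoxy-2α,19-bis(TBSO)labda-8,13-dien-15,16-olide, via hydroxybutenolide 28 (not isolated)
Conditions: O2, hν, tetraphenylporphyrin (cat.), iPr2NEt, CH2Cl2, −78 °C; then NaBH4, EtOH, 0 °C; 1 M HCl
Reagents that add atoms: oxygen O=O
Why: [4+2] photooxygenation of the 3-substituted furan with singlet oxygen and a hindered amine opens the endoperoxide at the less hindered C15–H to the 16-hydroxybutenolide, and borohydride reduction of its aldehyde tautomer with relactonisation gives the butenolide with C15 as carbonyl; the furan should react much faster than the hindered C8=C9 alkene.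

Step 23
Reactants: 29 6α-acetoxy-2α,19-bis(TBSO)labda-8,13-dien-15,16-olide
Product: 30 6α-acetoxy-2α,19-dihydroxylabda-8,13-dien-15,16-olide (CNP0231903.1)
Conditions: HF·pyridine, pyridine, THF, 0 °C → rt
Reagents that add atoms: none
Why: Fluoride-mediated desilylation under weakly acidic conditions should remove both TBS ethers and leave the acetate, the butenolide and the alkene untouched.

## Compound list

1 | 1,4-dioxaspiro[4.5]dec-6-en-8-one | O=C1C=CC2(OCCO2)CC1 | starting material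
2 | (8R)-1,4-dioxaspiro[4.5]dec-6-en-8-ol | O[C@H]1C=CC2(OCCO2)CC1 | intermediate
3 | (8R)-8-(TBSO)-1,4-dioxaspiro[4.5]dec-6-ene | CC(C)(C)[Si](C)(C)O[C@H]1C=CC2(OCCO2)CC1 | intermediate
4 | (4R)-4-(TBSO)cyclohex-2-en-1-one | CC(C)(C)[Si](C)(C)O[C@H]1C=CC(=O)CC1 | intermediate
5 | (4R)-4-(TBSO)-2-(hydroxymethyl)cyclohex-2-en-1-one | CC(C)(C)[Si](C)(C)O[C@H]1C=C(CO)C(=O)CC1 | intermediate
6 | (4R)-4-(TBSO)-2-[(TBSO)methyl]cyclohex-2-en-1-one | CC(C)(C)[Si](C)(C)O[C@H]1C=C(CO[Si](C)(C)C(C)(C)C)C(=O)CC1 | intermediate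
7 | (1S,4R)-4-(TBSO)-2-[(TBSO)methyl]cyclohex-2-en-1-ol, hydroxyl cis to the ring silyloxy group | O[C@H]1CC[C@@H](O[Si](C)(C)C(C)(C)C)C=C1CO[Si](C)(C)C(C)(C)C | intermediate
8 | (1R,2S,5R,6S)-5-(TBSO)-1-[(TBSO)methyl]bicyclo[4.1.0]heptan-2-ol, cyclopropane cis to both oxygens | O[C@H]1CC[C@@H](O[Si](C)(C)C(C)(C)C)[C@H]2C[C@@]12CO[Si](C)(C)C(C)(C)C | intermediate
9 | (1S,2R,4R)-4-(TBSO)-2-[(TBSO)methyl]-2-methylcyclohexan-1-ol | O[C@H]1CC[C@@H](O[Si](C)(C)C(C)(C)C)C[C@]1(C)CO[Si](C)(C)C(C)(C)C | intermediate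
10 | (2R,4R)-4-(TBSO)-2-[(TBSO)methyl]-2-methylcyclohexan-1-one | O=C1CC[C@@H](O[Si](C)(C)C(C)(C)C)C[C@]1(C)CO[Si](C)(C)C(C)(C)C | intermediate
11 | (2R,4R,6S)-4-(TBSO)-2-[(TBSO)methyl]-2,6-dimethylcyclohexan-1-one | O=C1[C@@H](C)C[C@@H](O[Si](C)(C)C(C)(C)C)C[C@]1(C)CO[Si](C)(C)C(C)(C)C | intermediate
12 | (4R,6R)-4-(TBSO)-6-[(TBSO)methyl]-2,6-dimethylcyclohex-1-en-1-yl trifluoromethanesulfonate | FC(F)(F)S(=O)(=O)OC1=C(C)C[C@@H](O[Si](C)(C)C(C)(C)C)C[C@]1(C)CO[Si](C)(C)C(C)(C)C | intermediate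
13 | (4R,6S)-1-(1-ethoxyethenyl)-4-(TBSO)-6-[(TBSO)methyl]-2,6-dimethylcyclohex-1-ene | CCOC(=C)C1=C(C)C[C@@H](O[Si](C)(C)C(C)(C)C)C[C@]1(C)CO[Si](C)(C)C(C)(C)C | intermediate
14 | 1-[(4R,6S)-4-(TBSO)-6-[(TBSO)methyl]-2,6-dimethylcyclohex-1-en-1-yl]ethan-1-one | CC(=O)C1=C(C)C[C@@H](O[Si](C)(C)C(C)(C)C)C[C@]1(C)CO[Si](C)(C)C(C)(C)C | intermediate
15 | triethyl({1-[(4R,6S)-4-(TBSO)-6-[(TBSO)methyl]-2,6-dimethylcyclohex-1-en-1-yl]ethenyl}oxy)silane (ring A silyloxydiene) | C=C(O[Si](CC)(CC)CC)C1=C(C)C[C@@H](O[Si](C)(C)C(C)(C)C)C[C@]1(C)CO[Si](C)(C)C(C)(C)C | intermediate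
16 | methyl but-2-ynoate | CC#CC(=O)OC | starting material
17 | methyl 2α,19-bis(TBSO)-6-(TESO)-12,13,14,15,16-pentanorlabda-5,8-dien-11-oate (bicyclic 5,8-diene, C6 silyl enol ether, C9 ester, C20 β) | COC(=O)C1=C(C)CC(O[Si](CC)(CC)CC)=C2[C@]1(C)C[C@@H](O[Si](C)(C)C(C)(C)C)C[C@]2(C)CO[Si](C)(C)C(C)(C)C | intermediate
18 | 2α,19-bis(TBSO)-6-(TESO)-12,13,14,15,16-pentanorlabda-5,8-dien-11-ol | OCC1=C(C)CC(O[Si](CC)(CC)CC)=C2[C@]1(C)C[C@@H](O[Si](C)(C)C(C)(C)C)C[C@]2(C)CO[Si](C)(C)C(C)(C)C | intermediate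
19 | 2α,19-bis(TBSO)-6-(TESO)-12,13,14,15,16-pentanorlabda-5,8-dien-11-yl methanesulfonate | CS(=O)(=O)OCC1=C(C)CC(O[Si](CC)(CC)CC)=C2[C@]1(C)C[C@@H](O[Si](C)(C)C(C)(C)C)C[C@]2(C)CO[Si](C)(C)C(C)(C)C | intermediate
20 | 11-chloro-2α,19-bis(TBSO)-6-(TESO)-12,13,14,15,16-pentanorlabda-5,8-diene | ClCC1=C(C)CC(O[Si](CC)(CC)CC)=C2[C@]1(C)C[C@@H](O[Si](C)(C)C(C)(C)C)C[C@]2(C)CO[Si](C)(C)C(C)(C)C | intermediate
21 | furan-3-ylmethanol | OCc1ccoc1 | starting material
22 | 3-(chloromethyl)furan | ClCc1ccoc1 | intermediate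
23 | (furan-3-ylmethyl)magnesium chloride | Cl[Mg]Cc1ccoc1 | intermediate
24 | 2α,19-bis(TBSO)-6-(TESO)-15,16-epoxylabda-5,8,13(16),14-tetraene (3-substituted furan on C12) | c1cc(CCC2=C(C)CC(O[Si](CC)(CC)CC)=C3[C@]2(C)C[C@@H](O[Si](C)(C)C(C)(C)C)C[C@]3(C)CO[Si](C)(C)C(C)(C)C)co1 | intermediate
25 | 2α,19-bis(TBSO)-15,16-epoxy-5α-labda-8,13(16),14-trien-6-one (trans-fused) | O=C1CC(C)=C(CCc2ccoc2)[C@@]2(C)C[C@@H](O[Si](C)(C)C(C)(C)C)C[C@](C)(CO[Si](C)(C)C(C)(C)C)[C@H]12 | intermediate
26 | 2α,19-bis(TBSO)-15,16-epoxy-5α-labda-8,13(16),14-trien-6α-ol | O[C@H]1CC(C)=C(CCc2ccoc2)[C@@]2(C)C[C@@H](O[Si](C)(C)C(C)(C)C)C[C@](C)(CO[Si](C)(C)C(C)(C)C)[C@H]12 | intermediate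
27 | 6α-acetoxy-2α,19-bis(TBSO)-15,16-epoxy-5α-labda-8,13(16),14-triene | CC(=O)O[C@H]1CC(C)=C(CCc2ccoc2)[C@@]2(C)C[C@@H](O[Si](C)(C)C(C)(C)C)C[C@](C)(CO[Si](C)(C)C(C)(C)C)[C@H]12 | intermediate
28 | 6α-acetoxy-2α,19-bis(TBSO)-16-hydroxylabda-8,13-dien-15,16-olide (C16 epimers) | CC(=O)O[C@H]1CC(C)=C(CCC2=CC(=O)OC2O)[C@@]2(C)C[C@@H](O[Si](C)(C)C(C)(C)C)C[C@](C)(CO[Si](C)(C)C(C)(C)C)[C@H]12 | intermediate
29 | 6α-acetoxy-2α,19-bis(TBSO)labda-8,13-dien-15,16-olide | CC(=O)O[C@H]1CC(C)=C(CCC2=CC(=O)OC2)[C@@]2(C)C[C@@H](O[Si](C)(C)C(C)(C)C)C[C@](C)(CO[Si](C)(C)C(C)(C)C)[C@H]12 | intermediate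
30 | 6α-acetoxy-2α,19-dihydroxylabda-8,13-dien-15,16-olide (CNP0231903.1) | CC(=O)O[C@H]1CC(C)=C(CCC2=CC(=O)OC2)[C@@]2(C)C[C@@H](O)C[C@](C)(CO)[C@H]12 | target

## Step count and risk

Total step count: 23. Longest linear sequence: 22 steps (steps 1–16 and 18–23; step 17 is a one-step side branch).

Steps most likely to fail:

1. Step 14 (key cycloaddition). The twisted, fully substituted diene may add too slowly at the crowded C10 terminus, so that the enol silyl group is lost thermally before addition, or the alkyne may add to both diene faces. Fallback: setting out from 15, a Diels–Alder reaction with the more reactive allenic ester methyl buta-2,3-dienoate (toluene, 110 °C) at its conjugated double bond should give the exocyclic-methylene adduct, methyl 2α,19-bis(TBSO)-6-(TESO)-12,13,14,15,16-pentanorlabda-5,8(17)-dien-11-oate F1. Base-mediated isomerisation (DBU cat., CH2Cl2) should then move the exocyclic alkene into conjugation with the ester, which comes back to the route at 17.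

2. Step 22 (furan to butenolide). Singlet oxygen may also undergo an ene reaction at the electron-rich tetrasubstituted C8=C9 alkene, or the hydroxybutenolide may be over-reduced. Fallback without any oxidant, setting out from 20 and coming back at 29:
   - Alkylation of 20 with 2-methylprop-2-en-1-ol deprotonated twice (n-BuLi, TMEDA, THF) should give the 2-substituted allylic alcohol 2α,19-bis(TBSO)-6-(TESO)-15-norlabda-5,8,13-trien-16-ol F2.
   - Enol ether cleavage as in step 19 gives 2α,19-bis(TBSO)-16-hydroxy-15-nor-5α-labda-8,13-dien-6-one F3.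
   - Dissolving-metal reduction as in step 20 gives 2α,19-bis(TBSO)-15-nor-5α-labda-8,13-diene-6α,16-diol F4.
   - Acryloyl chloride and Et3N at −78 °C acylate the primary allylic hydroxyl to 16-acryloyloxy-2α,19-bis(TBSO)-15-nor-5α-labda-8,13-dien-6α-ol F5.
   - Ac2O and DMAP give 6α-acetoxy-16-acryloyloxy-2α,19-bis(TBSO)-15-nor-5α-labda-8,13-diene F6.
   - Ring-closing metathesis with the second-generation Grubbs catalyst RuCl2(=CHPh)(PCy3)(H2IMes) (toluene, 80 °C) closes the butenolide between C13 and C14 and returns to 29; the tetrasubstituted C8=C9 alkene is inert to the catalyst.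

3. Step 20 (C6 carbinol). Under the basic dissolving-metal conditions the ketone may enolise toward C7 with migration of the C8=C9 alkene into conjugation, or protonation may give the axial epimer. Fallback that avoids the ketone altogether, setting out from 24 and coming back at 26:
   - CsF and PhNTf2 (DME, rt) should convert the silyl enol ether directly into the enol triflate 2α,19-bis(TBSO)-15,16-epoxylabda-5,8,13(16),14-tetraen-6-yl trifluoromethanesulfonate F7.
   - Palladium-catalysed formate reduction (Pd(OAc)2, PPh3, HCO2H, Et3N, DMF, 60 °C) gives the 5,8-diene 2α,19-bis(TBSO)-15,16-epoxylabda-5,8,13(16),14-tetraene F8.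
   - Hydroboration–oxidation (BH3·THF, 0 °C; NaOH, H2O2) of the trisubstituted C5=C6 alkene from the α face, as known for 4,4-disubstituted steroid 5-enes, should set 5α-H and 6α-OH together and returns to 26.

## Further compounds

F1 | step 14 | methyl 2α,19-bis(TBSO)-6-(TESO)-12,13,14,15,16-pentanorlabda-5,8(17)-dien-11-oate (C9 epimers, planarised on isomerisation) | COC(=O)C1C(=C)CC(O[Si](CC)(CC)CC)=C2[C@]1(C)C[C@@H](O[Si](C)(C)C(C)(C)C)C[C@]2(C)CO[Si](C)(C)C(C)(C)C
F2 | step 22 | 2α,19-bis(TBSO)-6-(TESO)-15-norlabda-5,8,13-trien-16-ol | OCC(=C)CCC1=C(C)CC(O[Si](CC)(CC)CC)=C2[C@]1(C)C[C@@H](O[Si](C)(C)C(C)(C)C)C[C@]2(C)CO[Si](C)(C)C(C)(C)C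
F3 | step 22 | 2α,19-bis(TBSO)-16-hydroxy-15-nor-5α-labda-8,13-dien-6-one | O=C1CC(C)=C(CCC(=C)CO)[C@@]2(C)C[C@@H](O[Si](C)(C)C(C)(C)C)C[C@](C)(CO[Si](C)(C)C(C)(C)C)[C@H]12
F4 | step 22 | 2α,19-bis(TBSO)-15-nor-5α-labda-8,13-diene-6α,16-diol | O[C@H]1CC(C)=C(CCC(=C)CO)[C@@]2(C)C[C@@H](O[Si](C)(C)C(C)(C)C)C[C@](C)(CO[Si](C)(C)C(C)(C)C)[C@H]12
F5 | step 22 | 16-acryloyloxy-2α,19-bis(TBSO)-15-nor-5α-labda-8,13-dien-6α-ol | O[C@H]1CC(C)=C(CCC(=C)COC(=O)C=C)[C@@]2(C)C[C@@H](O[Si](C)(C)C(C)(C)C)C[C@](C)(CO[Si](C)(C)C(C)(C)C)[C@H]12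
F6 | step 22 | 6α-acetoxy-16-acryloyloxy-2α,19-bis(TBSO)-15-nor-5α-labda-8,13-diene | CC(=O)O[C@H]1CC(C)=C(CCC(=C)COC(=O)C=C)[C@@]2(C)C[C@@H](O[Si](C)(C)C(C)(C)C)C[C@](C)(CO[Si](C)(C)C(C)(C)C)[C@H]12
F7 | step 20 | 2α,19-bis(TBSO)-15,16-epoxylabda-5,8,13(16),14-tetraen-6-yl trifluoromethanesulfonate | c1cc(CCC2=C(C)CC(OS(=O)(=O)C(F)(F)F)=C3[C@]2(C)C[C@@H](O[Si](C)(C)C(C)(C)C)C[C@]3(C)CO[Si](C)(C)C(C)(C)C)co1
F8 | step 20 | 2α,19-bis(TBSO)-15,16-epoxylabda-5,8,13(16),14-tetraene | c1cc(CCC2=C(C)CC=C3[C@]2(C)C[C@@H](O[Si](C)(C)C(C)(C)C)C[C@]3(C)CO[Si](C)(C)C(C)(C)C)co1
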